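**Retrosynthetic overview**
- Structural feature: in the chroman ring, C2 is a quaternary carbon that carries O1 and lies β to the benzylic C4 through C3. This O1–C2–C3–C4 array is what remains when a phenol oxygen adds to the β-carbon of a β-methyl enal whose methyl carbon (future C3) has first bonded to an aryl aldehyde carbon (future C4).
- Disconnections: O–CH3 last; then C2–CH3 back to a C2–CH2CHO arm (one carbon leaves as CO); then C4–H back to a C4–O bond that ties C4 to this arm as a lactol. The tricyclic lactol is cut at C3–C4 (vinylogous aldol) and O1–C2 (oxa-Michael) into a salicylaldehyde and (E)-phytenal.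
- Ring order: the benzene ring is bought; the dihydropyran ring and then the temporary lactol ring close in the key step; the lactol ring is opened again by C4–O hydrogenolysis.
- Fragments: the salicylaldehyde comes from 2,5-dimethylhydroquinone (monomethylation, ortho-formylation); phytenal comes from natural phytol, which supplies both side-chain stereocentres.

Key step: step 4

Assumption: the (R)-catalyst is taken to give the 2R centre, by analogy with the known domino reaction of phytenal with a salicylaldehyde; if the sense proves opposite, the (S)-catalyst is used, and either catalyst is the commercial diarylprolinol converted to its triethylsilyl ether (TESOTf, Et3N).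

Step 1
Reactants: 1 (2E,7R,11R)-3,7,11,15-tetramethylhexadec-2-en-1-ol (natural phytol)
Product: 2 (2E,7R,11R)-3,7,11,15-tetramethylhexadec-2-enal (phytenal)
Conditions: MnO2 (activated, excess), hexane, rt
Reagents that add atoms: none
Why: Activated MnO2 oxidises the primary allylic alcohol to the enal (allylic alcohol oxidation) and should leave the E double bond and the remote C7 and C11 centres untouched.

Step 2
Reactants: 3 2,5-dimethylbenzene-1,4-diol (2,5-dimethylhydroquinone)
Product: 4 4-methoxy-2,5-dimethylphenol
Conditions: MeI (0.5 equiv), K2CO3 (0.6 equiv), acetone, reflux, N2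
Reagents that add atoms: iodomethane, CI
Why: Williamson ether synthesis on a symmetric diol whose two hydroxyls are equivalent; the excess of diol should hold back the second alkylation, and unreacted diol and diether are removed by base extraction and chromatography.

Step 3
Reactants: 4 4-methoxy-2,5-dimethylphenol
Product: 5 2-hydroxy-5-methoxy-3,6-dimethylbenzaldehyde
Conditions: MgCl2, Et3N, (CH2O)n, MeCN, reflux; then 1 M HCl
Reagents that add atoms: paraformaldehyde (formaldehyde), C=O
Why: Casnati–Skattebøl ortho-formylation, in which the magnesium phenoxide delivers formaldehyde to the only free ortho position (C6 of 4) and a second formaldehyde oxidises the benzylic alkoxide to the aldehyde, so the position next to the methoxy group should not react.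

Step 4
Reactants: 5 2-hydroxy-5-methoxy-3,6-dimethylbenzaldehyde; 2 (2E,7R,11R)-3,7,11,15-tetramethylhexadec-2-enal
Product: 8 tricyclic lactol: (2R,4R)-6-methoxy-5,8-dimethyl-2-[(4R,8R)-4,8,12-trimethyltridecyl]chroman bridged C4–O–CH(OH)–CH2–C2 (lactol epimers), via iminium-bound aldol adduct 6 (not isolated), via ring-opened hydroxy aldehyde 7 (not isolated)
Conditions: (R)-2-{bis[3,5-bis(trifluoromethyl)phenyl][(triethylsilyl)oxy]methyl}pyrrolidine (30 mol %), PhCO2H (30 mol %), toluene, rt
Reagents that add atoms: none
Why: The amine condenses with 2 to an iminium ion that loses a proton from the C3 methyl group, and the unsubstituted CH2 terminus of the resulting dienamine adds to the aldehyde carbon of 5 (vinylogous aldol addition, C3–C4 bond), which restores the conjugated iminium ion 6. The phenol oxygen then adds to the β-carbon of 6 in a 6-exo-trig oxa-Michael closure (O1–C2 bond, dihydropyran ring), and after hydrolysis of the enamine the C4 hydroxyl of 7 adds to the freed aldehyde in a 6-exo-trig hemiacetalisation (lactol ring), which makes 8 the sink of an otherwise reversible sequence. The closest known reaction type is the diarylprolinol silyl ether catalysed domino aldol/oxa-Michael reaction of salicylaldehydes with β,β-disubstituted enals through dienamine and iminium activation. C2 is set by the catalyst, in the sense known for that reaction; C4 is selected by the bridge, because only the isomer with the C4 oxygen and the C2 acetaldehyde arm cis can close the lactol while the trans isomer reverts by retro-oxa-Michael and retro-aldol steps; the lactol carbon stays a mixture of epimers and is removed later. The step needs the dienamine to form at the methyl group and not at the C4 methylene of 2 (phytenal numbering), and to react at its γ-carbon: the methyl-derived dienamine offers an unhindered CH2 terminus whereas the methylene-derived one bears the long chain at its terminus, and adducts of the wrong pathways cannot reach the lactol and return to the pool by retro-aldol reaction.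

Step 5
Reactants: 8 tricyclic lactol
Product: 10 2-[(2R)-6-methoxy-5,8-dimethyl-2-[(4R,8R)-4,8,12-trimethyltridecyl]chroman-2-yl]acetaldehyde, via aldehyde hydrate 9 (not isolated)
Conditions: H2 (3 bar), 10% Pd/C, EtOAc–AcOH (4:1), rt
Reagents that add atoms: none
Why: Acid-assisted catalytic hydrogenolysis of a benzylic C–O bond: the C4–O bond of the lactol is benzylic to an arene with an ortho oxygen and should be cleaved on Pd under H2, which turns C4 into CH2 and leaves the arm as the geminal diol 9 that loses water to the aldehyde; the aliphatic aldehyde, the aryl methyl ether and the non-benzylic O1–C2 bond should survive these mild conditions, so C2 is untouched.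

Step 6
Reactants: 10 2-[(2R)-6-methoxy-5,8-dimethyl-2-[(4R,8R)-4,8,12-trimethyltridecyl]chroman-2-yl]acetaldehyde
Product: 11 (2R)-6-methoxy-2,5,8-trimethyl-2-[(4R,8R)-4,8,12-trimethyltridecyl]chroman (β-tocopherol methyl ether)
Conditions: RhCl(PPh3)3 (1.1 equiv), toluene, 90 °C, Ar
Reagents that add atoms: none
Why: Tsuji–Wilkinson decarbonylation: oxidative addition of the aldehyde C–H bond to RhCl(PPh3)3, CO extrusion and C–H reductive elimination should turn the primary CH2CHO arm into CH3; the alkyl group on rhodium has no β-hydrogen and C2 is not a reacting centre.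

Step 7
Reactants: 11 (2R)-6-methoxy-2,5,8-trimethyl-2-[(4R,8R)-4,8,12-trimethyltridecyl]chroman
Product: 12 (2R)-2,5,8-trimethyl-2-[(4R,8R)-4,8,12-trimethyltridecyl]chroman-6-ol, (2R,4'R,8'R)-β-tocopherol
Conditions: BBr3, CH2Cl2, −78 to 0 °C; then aq. NaHCO3
Reagents that add atoms: none
Why: Lewis-acid cleavage of an aryl methyl ether: BBr3 binds the unhindered methoxy oxygen and bromide attacks the methyl carbon (SN2), which at low temperature should be much faster than ionisation of the hindered tertiary O1–C2 bond, so the C2 configuration is kept.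

**Compound list**
1 | (2E,7R,11R)-3,7,11,15-tetramethylhexadec-2-en-1-ol (natural phytol) | OC/C=C(\C)CCC[C@H](C)CCC[C@H](C)CCCC(C)C | starting material
2 | (2E,7R,11R)-3,7,11,15-tetramethylhexadec-2-enal (phytenal) | O=C/C=C(\C)CCC[C@H](C)CCC[C@H](C)CCCC(C)C | intermediate
3 | 2,5-dimethylbenzene-1,4-diol (2,5-dimethylhydroquinone) | Cc1cc(O)c(C)cc1O | starting material
4 | 4-methoxy-2,5-dimethylphenol | COc1cc(C)c(O)cc1C | intermediate
5 | 2-hydroxy-5-methoxy-3,6-dimethylbenzaldehyde | COc1cc(C)c(O)c(C=O)c1C | intermediate
6 | (7R,11R)-3-[2-hydroxy-2-(2-hydroxy-5-methoxy-3,6-dimethylphenyl)ethyl]-7,11,15-trimethylhexadec-2-enal, carbinol epimers, drawn as the free enal and held in the flask as its iminium ion with the catalyst | O=CC=C(CC(O)c1c(O)c(C)cc(OC)c1C)CCC[C@H](C)CCC[C@H](C)CCCC(C)C | intermediate (not isolated)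
7 | 2-[(2R,4R)-4-hydroxy-6-methoxy-5,8-dimethyl-2-[(4R,8R)-4,8,12-trimethyltridecyl]chroman-2-yl]acetaldehyde (C4–OH and C2–CH2CHO cis) | Cc1cc(OC)c(C)c2c1O[C@@](CC=O)(C[C@H]2O)CCC[C@H](C)CCC[C@H](C)CCCC(C)C | intermediate (not isolated)
8 | tricyclic lactol: (2R,4R)-6-methoxy-5,8-dimethyl-2-[(4R,8R)-4,8,12-trimethyltridecyl]chroman with a C4–O–CH(OH)–CH2–C2 bridge, lactol epimers | Cc1cc(OC)c(C)c2c1O[C@]1(CC(O)O[C@@H]2C1)CCC[C@H](C)CCC[C@H](C)CCCC(C)C | intermediate
9 | 2-[(2R)-6-methoxy-5,8-dimethyl-2-[(4R,8R)-4,8,12-trimethyltridecyl]chroman-2-yl]ethane-1,1-diol (aldehyde hydrate) | Cc1cc(OC)c(C)c2c1O[C@@](CC(O)O)(CC2)CCC[C@H](C)CCC[C@H](C)CCCC(C)C | intermediate (not isolated)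
10 | 2-[(2R)-6-methoxy-5,8-dimethyl-2-[(4R,8R)-4,8,12-trimethyltridecyl]chroman-2-yl]acetaldehyde | Cc1cc(OC)c(C)c2c1O[C@@](CC=O)(CC2)CCC[C@H](C)CCC[C@H](C)CCCC(C)C | intermediate
11 | (2R)-6-methoxy-2,5,8-trimethyl-2-[(4R,8R)-4,8,12-trimethyltridecyl]chroman | Cc1cc(OC)c(C)c2c1O[C@](C)(CCC[C@H](C)CCC[C@H](C)CCCC(C)C)CC2 | intermediate
12 | (2R,4'R,8'R)-β-tocopherol | Cc1cc(O)c(C)c2c1O[C@](C)(CCC[C@H](C)CCC[C@H](C)CCCC(C)C)CC2 | target

Total steps: 7. Longest linear sequence: 6 steps (3 to 4, 5, 8, 10, 11, 12).

**Steps most likely to fail**

1. Step 4. The risk is poor facial selectivity in the oxa-Michael closure, so that both C2 epimers of the lactol form; they differ only in their relation to the remote side-chain centres and do not separate as such. The fallback moves the control from the catalyst to an auxiliary-assisted separation and sets out from 5 and 2. The same union run with no demand on the catalyst (pyrrolidine, PhCO2H, toluene, rt) should give 8 together with its (2S,4S)-epimer F1. Acetalisation of the mixture with (−)-menthol (PPTS, 4 Å sieves, CH2Cl2, rt) should give the menthyl acetal of the 2R,4R core F2 and the menthyl acetal of the 2S,4S core F3; the 2-deoxy lactol should exchange its hydroxyl far more readily than the benzylic C4–O bond ionises. These acetals are diastereomers at a rigid bicyclic core and should separate by chromatography or crystallisation. Hydrolysis of F2 (AcOH–THF–H2O, 40 °C) comes back to the route at 8 as a single C2 epimer.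

2. Step 5. The risk is incomplete cleavage of the hindered C4–O bond, or reduction or acid-induced condensation of the aldehyde that is set free in the same flask. The fallback takes the aldehyde out of play and sets out from 8. NaBH4 (MeOH–THF, 0 °C) should reduce the lactol through its open form to the diol F4. Ionic hydrogenation (Et3SiH, CF3CO2H, CH2Cl2, 0 °C; then K2CO3, MeOH) should remove the benzylic hydroxyl through the C4 cation stabilised by the ortho oxygen and give the primary alcohol F5. Dess–Martin periodinane (NaHCO3, CH2Cl2, rt) should oxidise F5 and come back to the route at 10.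

3. Step 6. The risk is loss of the aryloxy group by β-elimination from the alkylrhodium intermediate, which would open the dihydropyran ring, or slow CO extrusion at the neopentyl-type carbon with thermal retro-oxa-Michael decay of the aldehyde. The fallback is a radical decarboxylation and sets out from 10. Pinnick oxidation (NaClO2, NaH2PO4, 2-methyl-2-butene, t-BuOH–H2O, rt) should give the acid F6. Coupling with N-hydroxypyridine-2-thione (DCC, DMAP cat., CH2Cl2, dark) should give the thiohydroxamate ester F7. Irradiation of F7 with visible light in the presence of excess t-BuSH (toluene, rt) should expel CO2 and deliver hydrogen from the thiol faster than the primary radical can eject the aryloxy group (Barton reductive decarboxylation), coming back to the route at 11.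

**Further compounds**
F1 | step 4 | (2S,4S)-epimer of lactol 8 (C2 and C4 inverted, lactol epimers) | Cc1cc(OC)c(C)c2c1O[C@@]1(CC(O)O[C@H]2C1)CCC[C@H](C)CCC[C@H](C)CCCC(C)C
F2 | step 4 | (1R,2S,5R)-menthyl acetal of lactol 8 (2R,4R core, acetal carbon as formed) | Cc1cc(OC)c(C)c2c1O[C@]1(CC(O[C@@H]3C[C@H](C)CC[C@H]3C(C)C)O[C@@H]2C1)CCC[C@H](C)CCC[C@H](C)CCCC(C)C
F3 | step 4 | (1R,2S,5R)-menthyl acetal of the (2S,4S)-lactol F1 | Cc1cc(OC)c(C)c2c1O[C@@]1(CC(O[C@@H]3C[C@H](C)CC[C@H]3C(C)C)O[C@H]2C1)CCC[C@H](C)CCC[C@H](C)CCCC(C)C
F4 | step 5 | 2-(2-hydroxyethyl)-6-methoxy-5,8-dimethyl-2-[(4R,8R)-4,8,12-trimethyltridecyl]chroman-4-ol, C2 and C4 arranged as in 7 (CIP 2S,4R) | Cc1cc(OC)c(C)c2c1O[C@@](CCO)(C[C@H]2O)CCC[C@H](C)CCC[C@H](C)CCCC(C)C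
F5 | step 5 | 2-[(2R)-6-methoxy-5,8-dimethyl-2-[(4R,8R)-4,8,12-trimethyltridecyl]chroman-2-yl]ethanol | Cc1cc(OC)c(C)c2c1O[C@@](CCO)(CC2)CCC[C@H](C)CCC[C@H](C)CCCC(C)C
F6 | step 6 | 2-[(2R)-6-methoxy-5,8-dimethyl-2-[(4R,8R)-4,8,12-trimethyltridecyl]chroman-2-yl]acetic acid | Cc1cc(OC)c(C)c2c1O[C@@](CC(=O)O)(CC2)CCC[C@H](C)CCC[C@H](C)CCCC(C)C
F7 | step 6 | 2-thioxopyridin-1(2H)-yl ester of acid F6 (thiohydroxamate ester) | Cc1cc(OC)c(C)c2c1O[C@@](CC(=O)On1ccccc1=S)(CC2)CCC[C@H](C)CCC[C@H](C)CCCC(C)C
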